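**Strategy**

The pyridone ring of the 4-quinolone is cut at C3–C4 and N1–C2. This leaves an anthraniloyl unit (N1, C8a, C4a, C4 on the benzene ring) and a C2–C3 unit that carries the side chain. Since C3 sits between the C4 carbonyl and C2, which has ketone oxidation level, a temporary ester on C3 turns this unit into a β-keto ester. In one operation its enolate is C-acylated by isatoic anhydride, CO2 leaves and the freed aniline closes the ring onto the ketone. The precursor is ethyl 15-hydroxy-15-methyl-3-oxohexadecanoate, an open-chain β-keto ester with a free remote tertiary carbinol; the target is achiral.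

Key step: step 3

Remark on the chemistry: the target has no stereocentre and no stereogenic double bond, so the single compound drawn (as its 4-oxo-1H tautomer) is the only stereoisomer and nothing needs to be controlled. Eleven CH2 groups separate quinolone C2 from the carbinol carbon; compound 6 has the same eleven between its ketone carbon (the future C2) and the carbinol, ten from 3 and one from the terminal carbon of 4.

**Route**

Step 1
Reactants: 1 methyl 11-bromoundecanoate; 2 methylmagnesium bromide
Product: 3 12-bromo-2-methyldodecan-2-ol
Conditions: MeMgBr (2.3 equiv), THF, −10 → 0 °C; sat. aq NH4Cl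
Reagents that add atoms: methylmagnesium bromide, C[Mg]Br
Why: Double Grignard addition to the ester (through the methyl ketone) should give the gem-dimethyl carbinol, while the primary alkyl bromide is inert to MeMgBr at 0 °C without a coupling catalyst; no stereocentre is formed.

Step 2
Reactants: 3 12-bromo-2-methyldodecan-2-ol; 4 ethyl acetoacetate
Product: 6 ethyl 15-hydroxy-15-methyl-3-oxohexadecanoate, via sodium lithium dianion of ethyl acetoacetate 5 (not isolated)
Conditions: 4 (2.5 equiv), NaH (2.5 equiv), THF, 0 °C; n-BuLi (2.5 equiv), 0 °C; 3 (1 equiv), 0 °C → rt; AcOH, then H2O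
Reagents that add atoms: none
Why: Weiler dianion alkylation, in which the terminal (γ) carbanion of 5 is the more reactive site and displaces the primary bromide by SN2, one equivalent of 5 being spent on the carbinol proton (hence the excess), should give the γ-alkylated β-keto ester without any stereocentre.

Step 3
Reactants: 6 ethyl 15-hydroxy-15-methyl-3-oxohexadecanoate; 7 isatoic anhydride
Product: 10 ethyl 2-(12-hydroxy-12-methyltridecyl)-4-oxo-1,4-dihydroquinoline-3-carboxylate, via sodium enolate of ethyl 15-hydroxy-15-methyl-3-oxohexadecanoate 8 (not isolated), via ethyl 2-(2-aminobenzoyl)-15-hydroxy-15-methyl-3-oxohexadecanoate 9 (not isolated)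
Conditions: NaH (1.0 equiv), DMA, 0 °C → rt; 7 (1.3 equiv, in portions), 100–110 °C; aq AcOH to pH 6
Reagents that add atoms: none
Why: Enolate 8 attacks the anhydride-type C4 carbonyl of 7 through carbon (C3–C4 bond), the ring opens to an N-aryl carbamate that is protonated by the new, strongly acidic tricarbonyl C–H and loses CO2, and the aniline nitrogen of 9 then adds to the aliphatic ketone and water is lost to give the 4-pyridone. The closest known reaction type is the condensation of isatoic anhydrides with β-keto ester enolates to 2-substituted 4-oxo-1,4-dihydroquinoline-3-carboxylates, a Niementowski-type quinolone annulation. The one new ring (N1–C2–C3–C4–C4a–C8a) is closed at N1–C2 by a 6-exo-trig addition to the ketone carbonyl followed by dehydration. No stereocentre is created, since the labile tricarbonyl methine of 9 becomes sp2. The step needs acylation at C4 and not at the carbamate-type C2 of 7, which the higher electrophilicity of the aroyl anhydride carbonyl should secure, and closure onto the ketone and not the ester, which follows from the higher electrophilicity of the alkyl ketone and the stability of the enaminone formed. With one equivalent of base only the β-keto ester, far more acidic than the tertiary alcohol, is deprotonated, so the carbinol remains a bystander.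

Step 4
Reactants: 10 ethyl 2-(12-hydroxy-12-methyltridecyl)-4-oxo-1,4-dihydroquinoline-3-carboxylate
Product: 11 2-(12-hydroxy-12-methyltridecyl)-4-oxo-1,4-dihydroquinoline-3-carboxylic acid
Conditions: KOH (5 equiv), EtOH–H2O 3:1, reflux; AcOH to pH 5, 0 °C
Reagents that add atoms: potassium hydroxide, [K+].[OH-]
Why: Saponification (BAc2 ester hydrolysis) is slow here because the quinolone is deprotonated and the ester is flanked on both sides, so reflux is needed, but hydroxide touches neither the tertiary alcohol nor the pyridone and the 3-acid does not lose CO2 at this temperature.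

Step 5
Reactants: 11 2-(12-hydroxy-12-methyltridecyl)-4-oxo-1,4-dihydroquinoline-3-carboxylic acid
Product: 12 2-(12-hydroxy-12-methyltridecyl)quinolin-4(1H)-one (target)
Conditions: Cu2O (10 mol %), 1,10-phenanthroline (20 mol %), NMP–quinoline 3:1, 170–190 °C, N2
Reagents that add atoms: none
Why: Copper-catalysed protodecarboxylation of a heteroaryl carboxylic acid with both ortho positions substituted, which as a vinylogous β-keto acid is also thermally disposed to lose CO2, should give C3–H, and the basic amine medium keeps the tertiary carbinol from ionising and dehydrating.

**Compound list**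

1 | methyl 11-bromoundecanoate | COC(=O)CCCCCCCCCCBr | starting material
2 | methylmagnesium bromide | C[Mg]Br | starting material
3 | 12-bromo-2-methyldodecan-2-ol | CC(C)(O)CCCCCCCCCCBr | intermediate
4 | ethyl acetoacetate (ethyl 3-oxobutanoate) | CCOC(=O)CC(C)=O | starting material
5 | sodium lithium dianion of ethyl acetoacetate | [CH2-]C(=O)[CH-]C(=O)OCC.[Na+].[Li+] | intermediate (not isolated)
6 | ethyl 15-hydroxy-15-methyl-3-oxohexadecanoate | CCOC(=O)CC(=O)CCCCCCCCCCCC(C)(C)O | intermediate
7 | isatoic anhydride (2H-3,1-benzoxazine-2,4(1H)-dione) | O=C1Nc2ccccc2C(=O)O1 | starting material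
8 | sodium enolate of ethyl 15-hydroxy-15-methyl-3-oxohexadecanoate | CCOC(=O)[CH-]C(=O)CCCCCCCCCCCC(C)(C)O.[Na+] | intermediate (not isolated)
9 | ethyl 2-(2-aminobenzoyl)-15-hydroxy-15-methyl-3-oxohexadecanoate (labile methine, no defined configuration) | CCOC(=O)C(C(=O)c1ccccc1N)C(=O)CCCCCCCCCCCC(C)(C)O | intermediate (not isolated)
10 | ethyl 2-(12-hydroxy-12-methyltridecyl)-4-oxo-1,4-dihydroquinoline-3-carboxylate | CCOC(=O)c1c(CCCCCCCCCCCC(C)(C)O)[nH]c2ccccc2c1=O | intermediate
11 | 2-(12-hydroxy-12-methyltridecyl)-4-oxo-1,4-dihydroquinoline-3-carboxylic acid | OC(=O)c1c(CCCCCCCCCCCC(C)(C)O)[nH]c2ccccc2c1=O | intermediate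
12 | 2-(12-hydroxy-12-methyltridecyl)quinolin-4(1H)-one (CNP0171945.0, achiral) | CC(C)(O)CCCCCCCCCCCc1cc(=O)c2ccccc2[nH]1 | target

**Summary**

Total step count: 5
Longest linear sequence: 5 steps (1 → 3 → 6 → 10 → 11 → 12)

**Steps most likely to fail**

1. Step 3. The N–H of the anhydride may transfer its proton to the enolate, after which the anhydride opens to an isocyanate and condenses with itself, so that the enolate is returned unchanged. Ring closure onto the ester carbonyl instead of the ketone is a second possible leak. Fallback (Conrad–Limpach route): it sets out from 6 and comes back at the target 12, bypassing steps 3 to 5. Compound 6 would be condensed with aniline (cat. AcOH, 4 Å sieves, EtOH, 40–60 °C) to ethyl (2Z)-3-anilino-15-hydroxy-15-methylhexadec-2-enoate F1. F1 would then be dropped into diphenyl ether at about 250 °C for a few minutes, where thermal cyclisation onto the ortho carbon with loss of ethanol should give 12 directly. No carboxylic acid is present at any point in this sequence.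

2. Step 5. Loss of CO2 may be incomplete at the moderate temperature chosen, and raising the temperature brings the risk of water being eliminated from the tertiary carbinol. Fallback: it sets out from 11 and comes back at 12. Compound 11 would be decarboxylated by plain heating in diphenyl ether at 240–250 °C without regard for the carbinol. Any dehydrated material, 2-(12-methyltridec-11-en-1-yl)quinolin-4(1H)-one F2 and 2-(12-methyltridec-12-en-1-yl)quinolin-4(1H)-one F3, would be left in the crude product. The whole mixture would then be submitted to Mukaiyama hydration (Co(acac)2 cat., PhSiH3, O2, i-PrOH–THF, rt). Both olefin isomers should be hydrated in the Markovnikov sense at the same carbon and so return to 12.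

3. Step 2. The carbinol proton quenches part of the dianion, and the displacement of a long-chain primary bromide by the remaining dianion may be slow, so that conversion is low or elimination competes. Fallback: it sets out from 3 and comes back at 6, replacing the strongly basic alkylation by a protic-tolerant alkylation followed by chain extension through acylation.
   - Compound 3 would alkylate diethyl sodiomalonate (NaOEt, EtOH, reflux) to give diethyl 2-(11-hydroxy-11-methyldodecyl)propanedioate F4.
   - Saponification (KOH, aq EtOH; cold dilute HCl to pH 2) would give 2-(11-hydroxy-11-methyldodecyl)propanedioic acid F5.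
   - F5 would be decarboxylated in refluxing pyridine to 13-hydroxy-13-methyltetradecanoic acid F6.
   - F6 would be activated with carbonyldiimidazole (THF, rt) as 1-(13-hydroxy-13-methyltetradecanoyl)imidazole F7, which is not isolated. Treatment with magnesium ethyl malonate (potassium ethyl malonate, MgCl2, Et3N) and mildly acidic work-up with loss of CO2 (Masamune–Brooks homologation) should then give 6.

**Further compounds**

F1 | step 3 | ethyl (2Z)-3-anilino-15-hydroxy-15-methylhexadec-2-enoate | CCOC(=O)/C=C(\Nc1ccccc1)CCCCCCCCCCCC(C)(C)O
F2 | step 5 | 2-(12-methyltridec-11-en-1-yl)quinolin-4(1H)-one | CC(C)=CCCCCCCCCCCc1cc(=O)c2ccccc2[nH]1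
F3 | step 5 | 2-(12-methyltridec-12-en-1-yl)quinolin-4(1H)-one | C=C(C)CCCCCCCCCCCc1cc(=O)c2ccccc2[nH]1
F4 | step 2 | diethyl 2-(11-hydroxy-11-methyldodecyl)propanedioate | CCOC(=O)C(CCCCCCCCCCC(C)(C)O)C(=O)OCC
F5 | step 2 | 2-(11-hydroxy-11-methyldodecyl)propanedioic acid | OC(=O)C(CCCCCCCCCCC(C)(C)O)C(=O)O
F6 | step 2 | 13-hydroxy-13-methyltetradecanoic acid | CC(C)(O)CCCCCCCCCCCC(=O)O
F7 | step 2 | 1-(13-hydroxy-13-methyltetradecanoyl)imidazole | CC(C)(O)CCCCCCCCCCCC(=O)n1ccnc1
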